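**Retrosynthetic overview**

1. Target 23 comes from 22 in one fluoride treatment: the 2-alkoxypyridine N-oxide collapses to the N-hydroxy-2-pyridone and the silyl ether falls off.
2. Key disconnection: the ketone C(=O)–C3(pyridine) bond, made last by trapping the acyl radical of decalin aldehyde 12 (from its formyl C–H) on the nickel-bound pyridyl from bromide 21.
3. 21 comes from 2,4-difluoropyridine (ring bought): double SNAr, C5 bromination, aryllithium addition to epoxy ketone 14 (from the (S)-4-silyloxycyclohexenone by anti epoxidation), C3 bromination, N-oxidation.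
4. 12 comes from trienal 11 by an intramolecular Diels–Alder reaction (rings A and B of the decalin close together; four stereocentres follow from the C6 methyl). 11 comes from methyl crotonate and butenyl Grignard (catalytic asymmetric conjugate addition), cross-metathesis and a crotyl Wittig reaction.
5. Ring order: the epoxycyclohexane is fixed first and joined to the pyridine, the decalin is built separately, the two halves are united at the end, and the pyridone is revealed last.

Assumption: enone 13 is bought as the enantiopure silyl ether, and (S)-Tol-BINAP is taken to give the R ester in step 1 (if the sign of rotation of 3 shows the opposite sense, the R ligand is used).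

**Route**

Step 1
Reactants: 1 methyl (E)-but-2-enoate; 2 but-3-en-1-ylmagnesium bromide
Product: 3 methyl (3R)-3-methylhept-6-enoate
Conditions: CuI (2 mol%), (S)-Tol-BINAP (3 mol%), 2 (1.5 equiv, slow addition), t-BuOMe, −40 °C; then 1 M HCl
Reagents that add atoms: none
Why: Copper-catalysed asymmetric conjugate addition of a Grignard reagent to an enoate, in which the chiral bisphosphine–copper complex delivers the butenyl group to one face of the crotonate and sets the methyl-bearing centre as R (about 90–95% ee expected; the minor enantiomer is removed later as a separable diastereomer after step 12).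

Step 2
Reactants: 3 methyl (3R)-3-methylhept-6-enoate; 4 2-ethenyl-1,3-dioxolane
Product: 5 methyl (3R,6E)-7-(1,3-dioxolan-2-yl)-3-methylhept-6-enoate
Conditions: 4 (3 equiv), second-generation Hoveyda–Grubbs catalyst (3 mol%), CH2Cl2, 40 °C
Reagents that add atoms: none
Why: Olefin cross-metathesis of a terminal alkene with an acrolein acetal, driven by loss of ethene and run while 3 has only one alkene so that no ring-closing pathway exists (any Z isomer converges to E in step 4).

Step 3
Reactants: 5 methyl (3R,6E)-7-(1,3-dioxolan-2-yl)-3-methylhept-6-enoate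
Product: 6 (3R,6E)-7-(1,3-dioxolan-2-yl)-3-methylhept-6-enal
Conditions: DIBAL-H (1.1 equiv), CH2Cl2, −78 °C; Rochelle salt work-up
Reagents that add atoms: none
Why: Low-temperature DIBAL-H half-reduction of a methyl ester through the stable tetrahedral aluminium hemiacetal, which leaves the acetal and the stereocentre untouched.

Step 4
Reactants: 6 (3R,6E)-7-(1,3-dioxolan-2-yl)-3-methylhept-6-enal; 7 (E)-1-bromobut-2-ene
Product: 11 (2E,6R,8E,10E)-6-methyldodeca-2,8,10-trienal, via crotyltributylphosphonium bromide 8 (not isolated), via crotylidenetributylphosphorane 9 (not isolated), via triene acetal 10 (not isolated)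
Conditions: 7, PBu3, THF, rt; KOtBu, 0 °C; 6, −78 °C → rt; then 1 M HCl (aq), rt, 2 h
Reagents that add atoms: water (O)
Why: Wittig olefination with an allylic tributylphosphonium ylide, which is E-selective for the new C8=C9 bond, followed in the same flask by acid hydrolysis of the enal acetal, which also equilibrates C2=C3 to E.

Step 5
Reactants: 11 (2E,6R,8E,10E)-6-methyldodeca-2,8,10-trienal
Product: 12 (1R,2R,4aS,6R,8aR)-2,6-dimethyl-1,2,4a,5,6,7,8,8a-octahydronaphthalene-1-carbaldehyde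
Conditions: Et2AlCl (1.0 equiv), CH2Cl2, −78 → −40 °C; aq. NaHCO3
Reagents that add atoms: none
Why: Lewis-acid-promoted intramolecular Diels–Alder reaction through the endo, chair-like transition state with the C6 methyl equatorial, which sets C1, C2, C4a and C8a of the trans-decalin in one step (trienes carrying a Z diene bond do not cyclise at this temperature and are removed here).

Step 6
Reactants: 13 (4S)-4-[(tert-butyldimethylsilyl)oxy]cyclohex-2-en-1-one
Product: 14 (1R,5S,6S)-5-[(tert-butyldimethylsilyl)oxy]-7-oxabicyclo[4.1.0]heptan-2-one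
Conditions: 30% H2O2, benzyltrimethylammonium hydroxide (cat.), THF, 0 °C
Reagents that add atoms: hydrogen peroxide (OO)
Why: Weitz–Scheffer nucleophilic epoxidation in which hydroperoxide adds to the enone face opposite the bulky silyloxy group, giving the epoxide trans to the C–O bond as needed.

Step 7
Reactants: 15 2,4-difluoropyridine
Product: 16 2,4-bis[2-(trimethylsilyl)ethoxy]pyridine
Conditions: 2-(trimethylsilyl)ethanol (2.4 equiv), NaH (2.5 equiv), THF/DMF, 0 → 70 °C
Reagents that add atoms: 2-(trimethylsilyl)ethanol (C[Si](C)(C)CCO)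
Why: Double nucleophilic aromatic substitution (4-F first, then 2-F) by the alkoxide installs both pyridone oxygens as fluoride-cleavable ethers.

Step 8
Reactants: 16 2,4-bis[2-(trimethylsilyl)ethoxy]pyridine
Product: 17 5-bromo-2,4-bis[2-(trimethylsilyl)ethoxy]pyridine
Conditions: NBS (1.05 equiv), MeCN, 0 °C → rt, dark
Reagents that add atoms: N-bromosuccinimide (O=C1CCC(=O)N1Br)
Why: Electrophilic aromatic bromination goes to C5, which is para to the 2-alkoxy and ortho to the 4-alkoxy group and less hindered than C3 between the two ethers.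

Step 9
Reactants: 17 5-bromo-2,4-bis[2-(trimethylsilyl)ethoxy]pyridine; 14 (1R,5S,6S)-5-[(tert-butyldimethylsilyl)oxy]-7-oxabicyclo[4.1.0]heptan-2-one
Product: 19 (1R,2R,5S,6S)-2-{4,6-bis[2-(trimethylsilyl)ethoxy]pyridin-3-yl}-5-[(tert-butyldimethylsilyl)oxy]-7-oxabicyclo[4.1.0]heptan-2-ol, via pyridyllithium 18 (not isolated)
Conditions: 17, n-BuLi (1.05 equiv), THF, −78 °C, 20 min; 14, −78 °C, 1 h; AcOH quench
Reagents that add atoms: none
Why: Bromine–lithium exchange and 1,2-addition of the aryllithium to the ketone from the face anti to the α-epoxide oxygen (Felkin/Cornforth-type control) give the tertiary carbinol with OH cis to the epoxide.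

Step 10
Reactants: 19 (1R,2R,5S,6S)-2-{4,6-bis[2-(trimethylsilyl)ethoxy]pyridin-3-yl}-5-[(tert-butyldimethylsilyl)oxy]-7-oxabicyclo[4.1.0]heptan-2-ol
Product: 20 (1R,2R,5S,6S)-2-{5-bromo-4,6-bis[2-(trimethylsilyl)ethoxy]pyridin-3-yl}-5-[(tert-butyldimethylsilyl)oxy]-7-oxabicyclo[4.1.0]heptan-2-ol
Conditions: NBS (1.1 equiv), MeCN, 0 °C
Reagents that add atoms: N-bromosuccinimide (O=C1CCC(=O)N1Br)
Why: Electrophilic aromatic bromination at the only remaining activated ring position, the carbon between the two alkoxy groups (the later C3 of the pyridone).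

Step 11
Reactants: 20 (1R,2R,5S,6S)-2-{5-bromo-4,6-bis[2-(trimethylsilyl)ethoxy]pyridin-3-yl}-5-[(tert-butyldimethylsilyl)oxy]-7-oxabicyclo[4.1.0]heptan-2-ol
Product: 21 3-bromo-5-[(1R,2R,5S,6S)-5-[(tert-butyldimethylsilyl)oxy]-2-hydroxy-7-oxabicyclo[4.1.0]heptan-2-yl]-2,4-bis[2-(trimethylsilyl)ethoxy]pyridine 1-oxide
Conditions: mCPBA (1.5 equiv), NaHCO3, CH2Cl2, 0 °C → rt
Reagents that add atoms: 3-chloroperoxybenzoic acid (OOC(=O)c1cccc(Cl)c1)
Why: Peracid N-oxidation of the pyridine (made nucleophilic enough by the 4-alkoxy donor) puts in the N–O bond while the molecule still has no alkene.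

Step 12
Reactants: 21 3-bromo-5-[(1R,2R,5S,6S)-5-[(tert-butyldimethylsilyl)oxy]-2-hydroxy-7-oxabicyclo[4.1.0]heptan-2-yl]-2,4-bis[2-(trimethylsilyl)ethoxy]pyridine 1-oxide; 12 (1R,2R,4aS,6R,8aR)-2,6-dimethyl-1,2,4a,5,6,7,8,8a-octahydronaphthalene-1-carbaldehyde
Product: 22 3-[(1R,2R,4aS,6R,8aR)-2,6-dimethyl-1,2,4a,5,6,7,8,8a-octahydronaphthalene-1-carbonyl]-5-[(1R,2R,5S,6S)-5-[(tert-butyldimethylsilyl)oxy]-2-hydroxy-7-oxabicyclo[4.1.0]heptan-2-yl]-2,4-bis[2-(trimethylsilyl)ethoxy]pyridine 1-oxide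
Conditions: 21 (1 equiv), 12 (1.5 equiv), [Ir(dF(CF3)ppy)2(dtbbpy)]PF6 (1 mol%), NiBr2(dme) (10 mol%), dtbbpy (10 mol%), quinuclidine (10 mol%), K2CO3 (1.5 equiv), 1,4-dioxane, blue LEDs (450 nm), 25 °C, degassed
Reagents that add atoms: none
Why: Metallaphotoredox aldehyde C–H arylation (photoredox, hydrogen-atom-transfer and nickel catalysis together), in which photo-oxidised quinuclidine abstracts the formyl hydrogen of 12, the acyl σ-radical (C1 stays intact, and decarbonylation of this secondary acyl radical is slower than metal capture) is trapped by the aryl–nickel bromide formed from zerovalent nickel and 21, and the trivalent nickel acyl aryl reductively eliminates the hindered ketone, joining the two halves at the final oxidation level.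

Step 13
Reactants: 22 3-[(1R,2R,4aS,6R,8aR)-2,6-dimethyl-1,2,4a,5,6,7,8,8a-octahydronaphthalene-1-carbonyl]-5-[(1R,2R,5S,6S)-5-[(tert-butyldimethylsilyl)oxy]-2-hydroxy-7-oxabicyclo[4.1.0]heptan-2-yl]-2,4-bis[2-(trimethylsilyl)ethoxy]pyridine 1-oxide
Product: 23 3-[(1R,2R,4aS,6R,8aR)-2,6-dimethyl-1,2,4a,5,6,7,8,8a-octahydronaphthalene-1-carbonyl]-5-[(1R,2R,5S,6R)-2,5-dihydroxy-7-oxabicyclo[4.1.0]heptan-2-yl]-1,4-dihydroxypyridin-2(1H)-one
Conditions: TBAF (6 equiv), AcOH (3 equiv), THF, 0 °C → 40 °C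
Reagents that add atoms: none
Why: Fluoride-induced desilylation of the secondary silyl ether and β-elimination of both 2-(trimethylsilyl)ethyl ethers (good leaving groups: the N-oxido-pyridone and the acyl-conjugated 4-oxide) release ethene and give the 2-oxy N-oxide, which is the N-hydroxy-2-pyridone tautomer of the target; the acetic acid buffer suppresses epoxide migration.

**Compound list**

1 | methyl (E)-but-2-enoate | C/C=C/C(=O)OC | starting material
2 | but-3-en-1-ylmagnesium bromide | C=CCC[Mg]Br | starting material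
3 | methyl (3R)-3-methylhept-6-enoate | C=CCC[C@@H](C)CC(=O)OC | intermediate
4 | 2-ethenyl-1,3-dioxolane | C=CC1OCCO1 | starting material
5 | methyl (3R,6E)-7-(1,3-dioxolan-2-yl)-3-methylhept-6-enoate | C1COC(O1)/C=C/CC[C@@H](C)CC(=O)OC | intermediate
6 | (3R,6E)-7-(1,3-dioxolan-2-yl)-3-methylhept-6-enal | C1COC(O1)/C=C/CC[C@@H](C)CC=O | intermediate
7 | (E)-1-bromobut-2-ene | C/C=C/CBr | starting material
8 | [(2E)-but-2-en-1-yl]tributylphosphonium bromide | C/C=C/C[P+](CCCC)(CCCC)CCCC.[Br-] | intermediate (not isolated)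
9 | [(2E)-but-2-en-1-ylidene]tributylphosphorane | C/C=C/C=P(CCCC)(CCCC)CCCC | intermediate (not isolated)
10 | 2-[(1E,5R,7E,9E)-5-methylundeca-1,7,9-trien-1-yl]-1,3-dioxolane | C1COC(O1)/C=C/CC[C@@H](C)C/C=C/C=C/C | intermediate (not isolated)
11 | (2E,6R,8E,10E)-6-methyldodeca-2,8,10-trienal | O=C/C=C/CC[C@@H](C)C/C=C/C=C/C | intermediate
12 | (1R,2R,4aS,6R,8aR)-2,6-dimethyl-1,2,4a,5,6,7,8,8a-octahydronaphthalene-1-carbaldehyde | C[C@@H]1CC[C@H]2[C@H](C=O)[C@H](C)C=C[C@@H]2C1 | intermediate
13 | (4S)-4-[(tert-butyldimethylsilyl)oxy]cyclohex-2-en-1-one | O=C1C=C[C@@H](O[Si](C)(C)C(C)(C)C)CC1 | starting material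
14 | (1R,5S,6S)-5-[(tert-butyldimethylsilyl)oxy]-7-oxabicyclo[4.1.0]heptan-2-one | O=C1CC[C@H](O[Si](C)(C)C(C)(C)C)[C@H]2O[C@@H]12 | intermediate
15 | 2,4-difluoropyridine | Fc1ccnc(F)c1 | starting material
16 | 2,4-bis[2-(trimethylsilyl)ethoxy]pyridine | C[Si](C)(C)CCOc1ccnc(OCC[Si](C)(C)C)c1 | intermediate
17 | 5-bromo-2,4-bis[2-(trimethylsilyl)ethoxy]pyridine | C[Si](C)(C)CCOc1cc(OCC[Si](C)(C)C)c(Br)cn1 | intermediate
18 | {4,6-bis[2-(trimethylsilyl)ethoxy]pyridin-3-yl}lithium | C[Si](C)(C)CCOc1cc(OCC[Si](C)(C)C)c([Li])cn1 | intermediate (not isolated)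
19 | (1R,2R,5S,6S)-2-{4,6-bis[2-(trimethylsilyl)ethoxy]pyridin-3-yl}-5-[(tert-butyldimethylsilyl)oxy]-7-oxabicyclo[4.1.0]heptan-2-ol | C[Si](C)(C)CCOc1cc(OCC[Si](C)(C)C)c(cn1)[C@]2(O)CC[C@H](O[Si](C)(C)C(C)(C)C)[C@H]3O[C@H]32 | intermediate
20 | (1R,2R,5S,6S)-2-{5-bromo-4,6-bis[2-(trimethylsilyl)ethoxy]pyridin-3-yl}-5-[(tert-butyldimethylsilyl)oxy]-7-oxabicyclo[4.1.0]heptan-2-ol | C[Si](C)(C)CCOc1ncc(c(OCC[Si](C)(C)C)c1Br)[C@]2(O)CC[C@H](O[Si](C)(C)C(C)(C)C)[C@H]3O[C@H]32 | intermediate
21 | 3-bromo-5-[(1R,2R,5S,6S)-5-[(tert-butyldimethylsilyl)oxy]-2-hydroxy-7-oxabicyclo[4.1.0]heptan-2-yl]-2,4-bis[2-(trimethylsilyl)ethoxy]pyridine 1-oxide | C[Si](C)(C)CCOc1c(Br)c(OCC[Si](C)(C)C)c(c[n+]1[O-])[C@]2(O)CC[C@H](O[Si](C)(C)C(C)(C)C)[C@H]3O[C@H]32 | intermediate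
22 | 3-[(1R,2R,4aS,6R,8aR)-2,6-dimethyl-1,2,4a,5,6,7,8,8a-octahydronaphthalene-1-carbonyl]-5-[(1R,2R,5S,6S)-5-[(tert-butyldimethylsilyl)oxy]-2-hydroxy-7-oxabicyclo[4.1.0]heptan-2-yl]-2,4-bis[2-(trimethylsilyl)ethoxy]pyridine 1-oxide | C[C@@H]1CC[C@H]2[C@H](C(=O)c3c(OCC[Si](C)(C)C)c([C@]4(O)CC[C@H](O[Si](C)(C)C(C)(C)C)[C@H]5O[C@H]54)c[n+]([O-])c3OCC[Si](C)(C)C)[C@H](C)C=C[C@@H]2C1 | intermediate
23 | 3-[(1R,2R,4aS,6R,8aR)-2,6-dimethyl-1,2,4a,5,6,7,8,8a-octahydronaphthalene-1-carbonyl]-5-[(1R,2R,5S,6R)-2,5-dihydroxy-7-oxabicyclo[4.1.0]heptan-2-yl]-1,4-dihydroxypyridin-2(1H)-one | C[C@@H]1CC[C@H]2[C@H](C(=O)c3c(O)c([C@]4(O)CC[C@H](O)[C@H]5O[C@H]54)cn(O)c3=O)[C@H](C)C=C[C@@H]2C1 | target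

**Step count and risks**

Total step count: 13. Longest linear sequence: 7 steps (steps 1–5, 12, 13; the pyridine branch, steps 7–13, is equally long).

Steps most likely to fail:

Step 12. The bromide is flanked by two alkoxy groups, the N-oxide could be deoxygenated by low-valent nickel, and the secondary acyl radical can lose CO. The fallback sets out from 21 and 12. The tertiary alcohol of 21 is deprotonated with MeMgCl and the bromine is exchanged with i-PrMgCl·LiCl at −40 °C in THF. The pyridylmagnesium species is added to 12 to give the decalinyl(pyridyl)carbinol F1 as an epimer mixture. Dess–Martin oxidation in CH2Cl2 then gives the ketone, and the route is rejoined at 22.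

Step 11. The ring nitrogen of 20 sits next to an alkoxy group and feels the 3-bromine, so peracid oxidation may be slow. The fallback sets out from 19 and reverses the order of the two operations. The more basic, unbrominated pyridine is oxidised with mCPBA to the pyridine N-oxide carbinol F2. This N-oxide is then brominated with NBS at the carbon between the two alkoxy groups, and the route is rejoined at 21.

Step 13. Fluoride may cleave the two aryl 2-(trimethylsilyl)ethyl ethers only slowly, and a basic medium can move the epoxide (Payne-type) once the secondary alkoxide is free. The fallback sets out from 22 and unmasks in two acid-side stages instead of one fluoride stage. HF·pyridine in THF/pyridine at 0 °C removes only the silyl ether and gives the epoxy diol bis(silylethyl) ether F3. Brief treatment with TFA in CH2Cl2 at 0 °C then cleaves the two 2-(trimethylsilyl)ethyl ethers by acidolysis, and the route is rejoined at 23.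

Further compounds
F1 | step 12 | 3-{[(1R,2R,4aS,6R,8aR)-2,6-dimethyl-1,2,4a,5,6,7,8,8a-octahydronaphthalen-1-yl](hydroxy)methyl}-5-[(1R,2R,5S,6S)-5-[(tert-butyldimethylsilyl)oxy]-2-hydroxy-7-oxabicyclo[4.1.0]heptan-2-yl]-2,4-bis[2-(trimethylsilyl)ethoxy]pyridine 1-oxide (both epimers at the new carbinol carbon) | C[C@@H]1CC[C@H]2[C@H](C(O)c3c(OCC[Si](C)(C)C)c([C@]4(O)CC[C@H](O[Si](C)(C)C(C)(C)C)[C@H]5O[C@H]54)c[n+]([O-])c3OCC[Si](C)(C)C)[C@H](C)C=C[C@@H]2C1
F2 | step 11 | 5-[(1R,2R,5S,6S)-5-[(tert-butyldimethylsilyl)oxy]-2-hydroxy-7-oxabicyclo[4.1.0]heptan-2-yl]-2,4-bis[2-(trimethylsilyl)ethoxy]pyridine 1-oxide | C[Si](C)(C)CCOc1cc(OCC[Si](C)(C)C)c(c[n+]1[O-])[C@]2(O)CC[C@H](O[Si](C)(C)C(C)(C)C)[C@H]3O[C@H]32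
F3 | step 13 | 3-[(1R,2R,4aS,6R,8aR)-2,6-dimethyl-1,2,4a,5,6,7,8,8a-octahydronaphthalene-1-carbonyl]-5-[(1R,2R,5S,6R)-2,5-dihydroxy-7-oxabicyclo[4.1.0]heptan-2-yl]-2,4-bis[2-(trimethylsilyl)ethoxy]pyridine 1-oxide | C[C@@H]1CC[C@H]2[C@H](C(=O)c3c(OCC[Si](C)(C)C)c([C@]4(O)CC[C@H](O)[C@H]5O[C@H]54)c[n+]([O-])c3OCC[Si](C)(C)C)[C@H](C)C=C[C@@H]2C1
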